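## Retrosynthetic overview

1. Target 8 ⇐ protected trimer 7 by hydrogenolysis of 18 benzyl ethers.
2. 7 ⇐ digallate dimer 6 + C4–O electrophile 3 (upper C4–C8 bond, 4β).
3. 6 ⇐ dimer diol 4 + two equivalents of acid 5 (both gallate ester C–O bonds in one operation).
4. 4 ⇐ 2 + the same electrophile 3 (lower C4–C8 bond, 4β). 3 ⇐ 2 by the key C4–O bond formation, a catalytic dehydrogenative C4–H etherification. 2 ⇐ 1 by phenol benzylation.
5. No ring is built. Rings A, B and C of all three units and every C2/C3 stereocentre come from 1. The units are joined lower → middle → upper.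

Assumption: (−)-epicatechin and 3,4,5-tris(benzyloxy)benzoic acid are bought; α/β descriptors follow the usual flavan drawing (ring B of the 2R series is α).

## Route

Step 1
Reactants: 1 (−)-epicatechin
Product: 2 5,7,3′,4′-tetra-O-benzyl-(−)-epicatechin [(2R,3R)-5,7-bis(benzyloxy)-2-[3,4-bis(benzyloxy)phenyl]chroman-3-ol]
Conditions: BnBr (4.4 equiv), K2CO3 (5 equiv), DMF, 0 °C to rt, Ar, 16 h
Reagents that add atoms: benzyl bromide, BrCc1ccccc1
Why: Williamson etherification in which carbonate deprotonates only the four phenols and not the C3 alcohol, so the C2 and C3 stereocentres of 1 are carried over untouched.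

Step 2
Reactants: 2 5,7,3′,4′-tetra-O-benzyl-(−)-epicatechin
Product: 3 (2R,3R,4S)-5,7-bis(benzyloxy)-2-[3,4-bis(benzyloxy)phenyl]-4-(2-ethoxyethoxy)chroman-3-ol (the 4β-(2-ethoxyethoxy) ether of 2)
Conditions: DDQ (15 mol %), MnO2 (6 equiv), 2-ethoxyethanol (5 equiv), 2,6-dichloropyridine (1 equiv), 4 Å MS, CH2Cl2, rt
Reagents that add atoms: 2-ethoxyethanol, CCOCCO
Why: Proposed new method: a DDQ-catalysed dehydrogenative C4–H/O–H coupling in which solid MnO2 re-oxidises DDQH2, so the quinone acts only as a hydride shuttle; DDQ removes the pseudo-axial C4 hydride of 2 (the cation is stabilised by O1, 5-OBn and 7-OBn of ring A, whereas C2–H and the benzyl ether CH2 groups lack this stabilisation and the non-benzylic 3-OH is inert to MnO2), and 2-ethoxyethanol adds to the β-face anti to the 3α-OH and 2α-aryl to set 4S; the closest known reaction types are the stoichiometric DDQ C4-alkoxylation of benzylated flavan-3-ols and the DDQ-catalysed, MnO2-driven oxidative C–H functionalisation of benzylic ethers, which has not been shown on a flavan C4–H.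

Step 3
Reactants: 3 the 4β-(2-ethoxyethoxy) ether of 2; 2 5,7,3′,4′-tetra-O-benzyl-(−)-epicatechin
Product: 4 octa-O-benzyl procyanidin B2 [tetra-O-benzylepicatechin-(4β→8)-tetra-O-benzylepicatechin, both 3-OH free]
Conditions: Yb(OTf)3 (1 equiv), 2 (2.5 equiv, excess recovered), CH2Cl2, rt, 4 h
Reagents that add atoms: none
Why: Lewis-acid-promoted SN1 Friedel–Crafts alkylation through the flavan-4-yl cation, in which C8 of 2 (C6 is flanked by two benzyloxy groups) attacks the β-face anti to the 3α-OH and 2α-aryl and so sets the 4β (3,4-trans) interflavan stereocentre.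

Step 4
Reactants: 4 octa-O-benzyl procyanidin B2; 5 3,4,5-tris(benzyloxy)benzoic acid
Product: 6 octa-O-benzyl procyanidin B2 3,3″-bis[3,4,5-tris(benzyloxy)benzoate] (both 3-OH esterified)
Conditions: 5 (4 equiv), DCC (4 equiv), DMAP (0.5 equiv), CH2Cl2, rt to 40 °C, 48 h
Reagents that add atoms: none
Why: Steglich esterification through the acylpyridinium of 5, which acylates both secondary alcohols at oxygen so that the C3 configurations are retained.

Step 5
Reactants: 6 octa-O-benzyl procyanidin B2 bis(tri-O-benzylgallate); 3 the 4β-(2-ethoxyethoxy) ether of 2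
Product: 7 protected trimer [tetra-O-benzylepicatechin-(4β→8)-(tetra-O-benzylepicatechin 3-O-tri-O-benzylgallate)-(4β→8)-(tetra-O-benzylepicatechin 3-O-tri-O-benzylgallate); 18 benzyl ethers, upper 3-OH free]
Conditions: 6 (1.3 equiv), Yb(OTf)3 (1 equiv), CH2Cl2, rt; 3 (1.0 equiv) added over 2 h
Reagents that add atoms: none
Why: The same Friedel–Crafts interflavan coupling, in which the only unsubstituted C8 of 6 is on its upper unit and attack anti to the 3α-OH of the cation sets the second 4β stereocentre, while slow addition of 3 keeps its self-condensation low.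

Step 6
Reactants: 7 protected trimer
Product: 8 (−)-epicatechin-(4β→8)-(−)-epicatechin 3-O-gallate-(4β→8)-(−)-epicatechin 3-O-gallate (CNP0279403.1)
Conditions: H2 (1 atm), Pd(OH)2/C (20 wt %), THF/MeOH/H2O 20:20:1, rt, 3 h; filter, lyophilise, Sephadex LH-20
Reagents that add atoms: none
Why: Heterogeneous hydrogenolysis of the 18 benzyl ethers, which leaves the aryl esters, the interflavan bonds and all stereocentres untouched under neutral conditions.

## Compound list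

1 | (−)-epicatechin | O[C@@H]1Cc2c(O)cc(O)cc2O[C@@H]1c1ccc(O)c(O)c1 | starting material
2 | 5,7,3′,4′-tetra-O-benzyl-(−)-epicatechin | O[C@@H]1Cc2c(OCc3ccccc3)cc(OCc3ccccc3)cc2O[C@@H]1c1ccc(OCc2ccccc2)c(OCc2ccccc2)c1 | intermediate
3 | (2R,3R,4S)-5,7-bis(benzyloxy)-2-[3,4-bis(benzyloxy)phenyl]-4-(2-ethoxyethoxy)chroman-3-ol | O[C@@H]1[C@@H](OCCOCC)c2c(OCc3ccccc3)cc(OCc3ccccc3)cc2O[C@@H]1c1ccc(OCc2ccccc2)c(OCc2ccccc2)c1 | intermediate
4 | octa-O-benzyl procyanidin B2, tetra-O-benzylepicatechin-(4β→8)-tetra-O-benzylepicatechin | O[C@@H]1[C@@H](c2c(OCc3ccccc3)cc(OCc3ccccc3)c3c2O[C@H](c2ccc(OCc4ccccc4)c(OCc4ccccc4)c2)[C@H](O)C3)c2c(OCc3ccccc3)cc(OCc3ccccc3)cc2O[C@@H]1c1ccc(OCc2ccccc2)c(OCc2ccccc2)c1 | intermediate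
5 | 3,4,5-tris(benzyloxy)benzoic acid | OC(=O)c1cc(OCc2ccccc2)c(OCc2ccccc2)c(OCc2ccccc2)c1 | starting material
6 | octa-O-benzyl procyanidin B2 3,3″-bis[3,4,5-tris(benzyloxy)benzoate] | O=C(O[C@@H]1[C@@H](c2c(OCc3ccccc3)cc(OCc3ccccc3)c3c2O[C@H](c2ccc(OCc4ccccc4)c(OCc4ccccc4)c2)[C@H](OC(=O)c2cc(OCc4ccccc4)c(OCc4ccccc4)c(OCc4ccccc4)c2)C3)c2c(OCc3ccccc3)cc(OCc3ccccc3)cc2O[C@@H]1c1ccc(OCc2ccccc2)c(OCc2ccccc2)c1)c1cc(OCc2ccccc2)c(OCc2ccccc2)c(OCc2ccccc2)c1 | intermediate
7 | tetra-O-benzylepicatechin-(4β→8)-(tetra-O-benzylepicatechin 3-O-tri-O-benzylgallate)-(4β→8)-(tetra-O-benzylepicatechin 3-O-tri-O-benzylgallate) | O=C(O[C@@H]1[C@@H](c2c(OCc3ccccc3)cc(OCc3ccccc3)c3c2O[C@H](c2ccc(OCc4ccccc4)c(OCc4ccccc4)c2)[C@H](OC(=O)c2cc(OCc4ccccc4)c(OCc4ccccc4)c(OCc4ccccc4)c2)C3)c2c(OCc3ccccc3)cc(OCc3ccccc3)c([C@H]3c4c(OCc5ccccc5)cc(OCc5ccccc5)cc4O[C@H](c4ccc(OCc5ccccc5)c(OCc5ccccc5)c4)[C@@H]3O)c2O[C@@H]1c1ccc(OCc2ccccc2)c(OCc2ccccc2)c1)c1cc(OCc2ccccc2)c(OCc2ccccc2)c(OCc2ccccc2)c1 | intermediate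
8 | (−)-epicatechin-(4β→8)-(−)-epicatechin 3-O-gallate-(4β→8)-(−)-epicatechin 3-O-gallate | O=C(O[C@@H]1[C@@H](c2c(O)cc(O)c3c2O[C@H](c2ccc(O)c(O)c2)[C@H](OC(=O)c2cc(O)c(O)c(O)c2)C3)c2c(O)cc(O)c([C@H]3c4c(O)cc(O)cc4O[C@H](c4ccc(O)c(O)c4)[C@@H]3O)c2O[C@@H]1c1ccc(O)c(O)c1)c1cc(O)c(O)c(O)c1 | target

## Step count and risks

Total step count: 6. Longest linear sequence: 6 (1 → 2 → 3 → 4 → 6 → 7 → 8).

Three steps most likely to fail:

Step 2 (the new catalytic C4–H etherification). Turnover of DDQ by MnO2 may be slow on this substrate, or the product may be over-oxidised at C4. The fallback sets out from 2 and drops both catalytic turnover and the monodentate acetal. Stoichiometric DDQ (2 equiv) with ethylene glycol in CH2Cl2 gives the known chelating glycol ether (2R,3R,4S)-5,7-bis(benzyloxy)-2-[3,4-bis(benzyloxy)phenyl]-4-(2-hydroxyethoxy)chroman-3-ol F1. This is ionised by TiCl4 in CH2Cl2/THF at 0 °C in place of 3. The fallback comes back to the route at 4 (coupling with excess 2) and again at 7 (coupling with 6).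

Step 5 (upper interflavan bond). The electrophile 3 carries its own nucleophilic C8, so it can self-condense or add twice, which wastes the valuable dimer 6. The fallback sets out from 2 and caps that position. NBS in CH2Cl2 at −78 to 0 °C gives 8-bromo-5,7,3′,4′-tetra-O-benzyl-(−)-epicatechin F2. Stoichiometric DDQ with 2-ethoxyethanol gives the 4β-(2-ethoxyethoxy) ether of 8-bromo-tetra-O-benzylepicatechin F3. F3 (2 equiv) is coupled with 6 under Yb(OTf)3 to give the upper-unit 8-bromo derivative of 7 F4, which can neither self-condense at C8 nor chain-extend. Pd(OH)2/C, H2 and Et3N then remove the bromine together with all benzyl groups, and the fallback comes back to the route at 8.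

Step 4 (double esterification). The upper-unit 3-OH of 4 sits next to the bulky C4 aryl substituent and may stop at the mono-ester. The fallback sets out from 2 and 3 and esterifies before the C–C coupling. DCC/DMAP with 5 converts 2 into 5,7,3′,4′-tetra-O-benzyl-(−)-epicatechin 3-O-[3,4,5-tris(benzyloxy)benzoate] F5 and 3 into the 3-O-[3,4,5-tris(benzyloxy)benzoate] of 3 F6. TMSOTf-catalysed coupling of F6 with F5 in CH2Cl2 at −78 to −30 °C follows, with α-face participation of the ester reinforcing β-attack, and the fallback comes back to the route at 6.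

## Further compounds

F1 | step 2 | (2R,3R,4S)-5,7-bis(benzyloxy)-2-[3,4-bis(benzyloxy)phenyl]-4-(2-hydroxyethoxy)chroman-3-ol | O[C@@H]1[C@@H](OCCO)c2c(OCc3ccccc3)cc(OCc3ccccc3)cc2O[C@@H]1c1ccc(OCc2ccccc2)c(OCc2ccccc2)c1
F2 | step 5 | 8-bromo-5,7,3′,4′-tetra-O-benzyl-(−)-epicatechin | O[C@@H]1Cc2c(OCc3ccccc3)cc(OCc3ccccc3)c(Br)c2O[C@@H]1c1ccc(OCc2ccccc2)c(OCc2ccccc2)c1
F3 | step 5 | 4β-(2-ethoxyethoxy) ether of 8-bromo-tetra-O-benzylepicatechin | O[C@@H]1[C@@H](OCCOCC)c2c(OCc3ccccc3)cc(OCc3ccccc3)c(Br)c2O[C@@H]1c1ccc(OCc2ccccc2)c(OCc2ccccc2)c1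
F4 | step 5 | upper-unit 8-bromo derivative of 7 | O=C(O[C@@H]1[C@@H](c2c(OCc3ccccc3)cc(OCc3ccccc3)c3c2O[C@H](c2ccc(OCc4ccccc4)c(OCc4ccccc4)c2)[C@H](OC(=O)c2cc(OCc4ccccc4)c(OCc4ccccc4)c(OCc4ccccc4)c2)C3)c2c(OCc3ccccc3)cc(OCc3ccccc3)c([C@H]3c4c(OCc5ccccc5)cc(OCc5ccccc5)c(Br)c4O[C@H](c4ccc(OCc5ccccc5)c(OCc5ccccc5)c4)[C@@H]3O)c2O[C@@H]1c1ccc(OCc2ccccc2)c(OCc2ccccc2)c1)c1cc(OCc2ccccc2)c(OCc2ccccc2)c(OCc2ccccc2)c1
F5 | step 4 | 5,7,3′,4′-tetra-O-benzyl-(−)-epicatechin 3-O-[3,4,5-tris(benzyloxy)benzoate] | O=C(O[C@@H]1Cc2c(OCc3ccccc3)cc(OCc3ccccc3)cc2O[C@@H]1c1ccc(OCc2ccccc2)c(OCc2ccccc2)c1)c1cc(OCc2ccccc2)c(OCc2ccccc2)c(OCc2ccccc2)c1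
F6 | step 4 | 3-O-[3,4,5-tris(benzyloxy)benzoate] of 3 | O=C(O[C@@H]1[C@@H](OCCOCC)c2c(OCc3ccccc3)cc(OCc3ccccc3)cc2O[C@@H]1c1ccc(OCc2ccccc2)c(OCc2ccccc2)c1)c1cc(OCc2ccccc2)c(OCc2ccccc2)c(OCc2ccccc2)c1
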